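**Strategy.** The target is cut back to an acyclic nitro dialdehyde whose C8–C9–C10–C1–C2–C3–C4–C5 chain, with both methyl branches (C14, C15), is the skeleton of geranyl acetate. One prolinol ether catalyst closes both rings in one operation: as an iminium ion it lets the allylic nitronate carbon C5 add to the β,β-disubstituted enal carbon C10 (ring A, quaternary C10); as an enamine it then joins C7 to the aldehyde carbon C8 (ring B). The step exploits the 1,3-relationship C8(O)–C9–C10 and the oxidised ring-fusion carbon C5: its nitro group later delivers oxygen to C3 and leaves the Δ4 alkene for the final singlet-oxygen ene reaction.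

Key step: step 7

Remark: locants C1–C15 and α/β follow eudesmane numbering (β = face of the C10 methyl). The C3=C4 alkene of 4–8 is drawn E as formed in step 1; it is assumed to equilibrate in step 7 through the conjugated nitroalkene tautomer, so its geometry is not critical.

Step 1
Reactants: 1 geranyl acetate, (2E)-3,7-dimethylocta-2,6-dien-1-yl acetate
Product: 2 (2E,6E)-8-hydroxy-3,7-dimethylocta-2,6-dien-1-yl acetate
Conditions: SeO2 (cat.), t-BuOOH, salicylic acid (cat.), CH2Cl2, rt
Reagents that add atoms: tert-butyl hydroperoxide, CC(C)(C)OO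
Why: Selenium dioxide allylic oxidation (ene reaction, then [2,3]-sigmatropic shift) should hydroxylate the (E)-methyl group of the electron-rich terminal trisubstituted alkene, because the 2,3-alkene is deactivated by its allylic acetate.

Step 2
Reactants: 2 (2E,6E)-8-hydroxy-3,7-dimethylocta-2,6-dien-1-yl acetate
Product: 3 (2E,6E)-8-bromo-3,7-dimethylocta-2,6-dien-1-yl acetate
Conditions: CBr4, PPh3, CH2Cl2, 0 °C
Reagents that add atoms: carbon tetrabromide, BrC(Br)(Br)Br
Why: Appel bromination should convert the primary allylic alcohol to the bromide under neutral conditions that leave the acetate and both alkene geometries untouched.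

Step 3
Reactants: 3 (2E,6E)-8-bromo-3,7-dimethylocta-2,6-dien-1-yl acetate
Product: 4 (2E,6E)-3,7-dimethyl-8-nitroocta-2,6-dien-1-yl acetate
Conditions: NaNO2, urea, DMF, −20 °C to rt
Reagents that add atoms: sodium nitrite, [Na+].[O-]N=O
Why: Kornblum nitrite displacement (SN2 at the unhindered primary allylic carbon, N-attack of the ambident nitrite favoured in DMF) should give the primary allylic nitro compound.

Step 4
Reactants: 4 (2E,6E)-3,7-dimethyl-8-nitroocta-2,6-dien-1-yl acetate; 5 methyl acrylate
Product: 6 methyl (5E,9E)-11-acetoxy-5,9-dimethyl-4-nitroundeca-5,9-dienoate (racemic at the nitro carbon)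
Conditions: DBU (10 mol%), MeCN, 0 °C
Reagents that add atoms: none
Why: Base-catalysed Michael addition of the delocalised allylic nitronate should occur at its α-carbon (the nitro-bearing carbon, future C5), the kinetic site of such anions, and appends C6, C7 and C11; the new stereocentre is racemic and is erased as a nitronate in step 7.

Step 5
Reactants: 6 methyl (5E,9E)-11-acetoxy-5,9-dimethyl-4-nitroundeca-5,9-dienoate
Product: 7 (2E,6E)-3,7-dimethyl-8-nitroundeca-2,6-diene-1,11-diol
Conditions: DIBAL-H (excess), CH2Cl2, −78 to −20 °C; Rochelle salt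
Reagents that add atoms: none
Why: DIBAL-H reduction should take the methyl ester to the primary alcohol and cleave the acetate in the same operation, the aliphatic nitro group being inert to aluminium hydrides at low temperature.

Step 6
Reactants: 7 (2E,6E)-3,7-dimethyl-8-nitroundeca-2,6-diene-1,11-diol
Product: 8 (2E,6E)-3,7-dimethyl-8-nitroundeca-2,6-dienedial
Conditions: Dess–Martin periodinane, NaHCO3, CH2Cl2, 0 °C to rt
Reagents that add atoms: none
Why: Dess–Martin oxidation should convert both primary alcohols into aldehydes under buffered, non-basic conditions, giving the (E)-enal without isomerisation and without touching the acidic nitroalkane.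

Step 7
Reactants: 8 (2E,6E)-3,7-dimethyl-8-nitroundeca-2,6-dienedial
Product: 10 3-hydroxy-4a,8-dimethyl-8a-nitro-1,2,3,4,4a,5,6,8a-octahydronaphthalene-2-carbaldehyde (trans-fused; 10β-Me, 5α-NO2, 7β-CHO, 8α-OH, Δ3), via cyclohexene nitro dialdehyde 9 (not isolated)
Conditions: α,α-diphenylprolinol trimethylsilyl ether (20 mol%, of the hand that gives the 10R product), PhCO2H (20 mol%), toluene (0.02 M), rt
Reagents that add atoms: none
Why: The amine condenses with the enal of 8 to an iminium ion, to whose β-carbon C10 the allylic nitronate carbon C5 adds (only the Z nitronate can cyclise); hydrolysis gives 9, whose unhindered aldehyde forms an enamine that adds through C7 to the C8 aldehyde. The closest known reaction type is the iminium–enamine Michael/aldol domino of diarylprolinol silyl ethers, which includes nitroalkane additions to β,β-disubstituted enals that create quaternary centres and 6-enolexo aldol cyclisations of dialdehydes. Ring A closes in the 6-exo-trig mode (attack through the γ-carbon C3 would need a four-membered ring) and ring B in the 6-(enolexo)-exo-trig mode. C10 is set by the catalyst, whose CPh2OSiMe3 group shields the Si face of C10 in the (E)-iminium ion so that C5 adds to the Re face (10R); C5 is set by a chair-like transition state with both tethered arms equatorial and the nitro group axial and anti to the C10 methyl; C7 takes the equatorial position and stays epimerisable, and the C8 hydroxyl forms equatorial, which steps 9 and 10 correct. The step needs the two aldehydes to keep distinct roles, which the substrate secures because the C9 methylene next to the quaternary centre is a poor enamine donor while C7 is unhindered, and it needs high dilution to suppress intermolecular aldol reactions.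

Step 8
Reactants: 10 3-hydroxy-4a,8-dimethyl-8a-nitro-1,2,3,4,4a,5,6,8a-octahydronaphthalene-2-carbaldehyde
Product: 11 3-ethynyl-5,8a-dimethyl-4a-nitro-1,2,3,4,4a,7,8,8a-octahydronaphthalen-2-ol (8α-OH, 7β-ethynyl)
Conditions: dimethyl (1-diazo-2-oxopropyl)phosphonate, K2CO3, MeOH, 0 °C to rt
Reagents that add atoms: dimethyl (1-diazo-2-oxopropyl)phosphonate, COP(=O)(OC)C(=[N+]=[N-])C(C)=O
Why: Ohira–Bestmann (Seyferth–Gilbert) homologation should convert the aldehyde carbon C11 into a terminal alkyne, adding C13, under carbonate/methanol conditions mild enough for the β-hydroxy aldehyde; any epimerisation at C7 only reinforces the equatorial arrangement.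

Step 9
Reactants: 11 3-ethynyl-5,8a-dimethyl-4a-nitro-1,2,3,4,4a,7,8,8a-octahydronaphthalen-2-ol (8α-OH)
Product: 12 3-ethynyl-5,8a-dimethyl-4a-nitro-3,4,4a,7,8,8a-hexahydronaphthalen-2(1H)-one
Conditions: Dess–Martin periodinane, NaHCO3, CH2Cl2, 0 °C
Reagents that add atoms: none
Why: Dess–Martin oxidation should give the 8-ketone and remove the provisional C8 stereocentre, the buffered conditions avoiding isomerisation of the β,γ-alkynyl ketone to an allenone.

Step 10
Reactants: 12 3-ethynyl-5,8a-dimethyl-4a-nitro-3,4,4a,7,8,8a-hexahydronaphthalen-2(1H)-one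
Product: 13 3-ethynyl-5,8a-dimethyl-4a-nitro-1,2,3,4,4a,7,8,8a-octahydronaphthalen-2-ol (8β-OH, axial)
Conditions: L-Selectride, THF, −78 °C; H2O
Reagents that add atoms: none
Why: Bulky hydride reduction (L-Selectride) should deliver hydride along the equatorial trajectory from the α face, since axial approach on the β face is blocked by the syn-axial C10 methyl group, giving the axial 8β-alcohol.

Step 11
Reactants: 13 3-ethynyl-5,8a-dimethyl-4a-nitro-1,2,3,4,4a,7,8,8a-octahydronaphthalen-2-ol (8β-OH)
Product: 14 3-ethynyl-5,8a-dimethyl-4a-nitro-1,2,3,4,4a,7,8,8a-octahydronaphthalen-2-yl acetate (8β-OAc)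
Conditions: Ac2O, DMAP, pyridine, 40 °C
Reagents that add atoms: acetic anhydride, CC(=O)OC(C)=O
Why: DMAP-catalysed acylation should acetylate the hindered axial alcohol before any ester is present at C12, so that no γ-lactone can form.

Step 12
Reactants: 14 3-ethynyl-5,8a-dimethyl-4a-nitro-1,2,3,4,4a,7,8,8a-octahydronaphthalen-2-yl acetate
Product: 15 methyl 2-[3-acetoxy-4a,8-dimethyl-8a-nitro-1,2,3,4,4a,5,6,8a-octahydronaphthalen-2-yl]prop-2-enoate (5α-NO2, 7β, 8β-OAc)
Conditions: Pd(OAc)2 (cat.), 2-(diphenylphosphino)pyridine, MsOH (cat.), CO (10 bar), MeOH, 45 °C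
Reagents that add atoms: carbon monoxide, [C-]#[O+]; methanol, CO
Why: Palladium/2-pyridylphosphine-catalysed Markovnikov methoxycarbonylation of the terminal alkyne should place the ester on the internal carbon C11 and leave C13 as the methylene, giving the 2-substituted acrylate directly; it is run before the nitro group is traded for the acid-labile allylic alcohol.

Step 13
Reactants: 15 methyl 2-[3-acetoxy-4a,8-dimethyl-8a-nitro-1,2,3,4,4a,5,6,8a-octahydronaphthalen-2-yl]prop-2-enoate
Product: 17 methyl 2-[3-acetoxy-7-hydroxy-4a,8-dimethyl-1,2,3,4,4a,5,6,7-octahydronaphthalen-2-yl]prop-2-enoate (3α-OH, Δ4), via allylic nitrite 16 (not isolated)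
Conditions: toluene, BHT (cat.), 90 °C; then MeOH, rt
Reagents that add atoms: none
Why: Thermal allylic nitro-to-nitrite [2,3]-sigmatropic rearrangement should be driven by relief of strain at the quaternary C5 and formation of the tetrasubstituted C4=C5 alkene, and being suprafacial it should deliver oxygen from the axial 5α-nitro group to the α face of C3; methanol then cleaves the nitrite ester by transnitrosation.

Step 14
Reactants: 17 methyl 2-[3-acetoxy-7-hydroxy-4a,8-dimethyl-1,2,3,4,4a,5,6,7-octahydronaphthalen-2-yl]prop-2-enoate (3α-OH)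
Product: 18 methyl 2-[3-acetoxy-4a,8-dimethyl-7-(2-methylpropanoyloxy)-1,2,3,4,4a,5,6,7-octahydronaphthalen-2-yl]prop-2-enoate (3β-ester)
Conditions: i-PrCO2H, PPh3, DIAD, THF, 0 °C to rt
Reagents that add atoms: isobutyric acid, CC(C)C(=O)O
Why: Mitsunobu esterification should proceed by SN2 inversion at the pseudoaxial allylic 3α-alcohol to give the equatorial 3β-isobutyrate, SN2′ attack being excluded because C5 is fully substituted.

Step 15
Reactants: 18 methyl 2-[3-acetoxy-4a,8-dimethyl-7-(2-methylpropanoyloxy)-1,2,3,4,4a,5,6,7-octahydronaphthalen-2-yl]prop-2-enoate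
Product: 19 methyl 2-[3-acetoxy-8a-hydroperoxy-4a-methyl-8-methylidene-7-(2-methylpropanoyloxy)decahydronaphthalen-2-yl]prop-2-enoate (CNP0244758.1; 3β-ester, 5α-OOH, 7β, 8β-OAc, 10β-Me)
Conditions: O2, tetraphenylporphyrin (cat.), visible light, CH2Cl2, −20 °C
Reagents that add atoms: dioxygen, O=O
Why: Schenck ene reaction of singlet oxygen with the electron-rich tetrasubstituted alkene should occur on the α face anti to the axial C10 methyl, with hydrogen abstraction from the C15 methyl on the more crowded C15/C6 side (cis effect; H-6α lies in the alkene plane and H-3α is geminal to the acyloxy group), so that oxygen bonds to C5 and the double bond moves to C4=C15, while the acrylate is too electron-poor to react.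

**Compound list**
1 | geranyl acetate | CC(C)=CCC/C(C)=C/COC(C)=O | starting material
2 | (2E,6E)-8-hydroxy-3,7-dimethylocta-2,6-dien-1-yl acetate | OC/C(C)=C/CC/C(C)=C/COC(C)=O | intermediate
3 | (2E,6E)-8-bromo-3,7-dimethylocta-2,6-dien-1-yl acetate | BrC/C(C)=C/CC/C(C)=C/COC(C)=O | intermediate
4 | (2E,6E)-3,7-dimethyl-8-nitroocta-2,6-dien-1-yl acetate | [O-][N+](=O)C/C(C)=C/CC/C(C)=C/COC(C)=O | intermediate
5 | methyl acrylate | C=CC(=O)OC | starting material
6 | methyl (5E,9E)-11-acetoxy-5,9-dimethyl-4-nitroundeca-5,9-dienoate | COC(=O)CCC([N+](=O)[O-])/C(C)=C/CC/C(C)=C/COC(C)=O | intermediate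
7 | (2E,6E)-3,7-dimethyl-8-nitroundeca-2,6-diene-1,11-diol | OCCCC([N+](=O)[O-])/C(C)=C/CC/C(C)=C/CO | intermediate
8 | (2E,6E)-3,7-dimethyl-8-nitroundeca-2,6-dienedial | O=CCCC([N+](=O)[O-])/C(C)=C/CC/C(C)=C/C=O | intermediate
9 | 3-[2,6-dimethyl-1-nitro-6-(2-oxoethyl)cyclohex-2-en-1-yl]propanal (nitro trans to the C6 methyl; not isolated) | O=CCC[C@@]1([N+](=O)[O-])C(C)=CCC[C@]1(C)CC=O | intermediate
10 | 3-hydroxy-4a,8-dimethyl-8a-nitro-1,2,3,4,4a,5,6,8a-octahydronaphthalene-2-carbaldehyde (10β-Me, 5α-NO2, 7β-CHO, 8α-OH) | O=C[C@H]1C[C@@]2([N+](=O)[O-])C(C)=CCC[C@]2(C)C[C@@H]1O | intermediate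
11 | 3-ethynyl-5,8a-dimethyl-4a-nitro-1,2,3,4,4a,7,8,8a-octahydronaphthalen-2-ol (8α-OH) | C#C[C@H]1C[C@@]2([N+](=O)[O-])C(C)=CCC[C@]2(C)C[C@@H]1O | intermediate
12 | 3-ethynyl-5,8a-dimethyl-4a-nitro-3,4,4a,7,8,8a-hexahydronaphthalen-2(1H)-one | C#C[C@H]1C[C@@]2([N+](=O)[O-])C(C)=CCC[C@]2(C)CC1=O | intermediate
13 | 3-ethynyl-5,8a-dimethyl-4a-nitro-1,2,3,4,4a,7,8,8a-octahydronaphthalen-2-ol (8β-OH) | C#C[C@H]1C[C@@]2([N+](=O)[O-])C(C)=CCC[C@]2(C)C[C@H]1O | intermediate
14 | 3-ethynyl-5,8a-dimethyl-4a-nitro-1,2,3,4,4a,7,8,8a-octahydronaphthalen-2-yl acetate (8β-OAc) | C#C[C@H]1C[C@@]2([N+](=O)[O-])C(C)=CCC[C@]2(C)C[C@H]1OC(C)=O | intermediate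
15 | methyl 2-[3-acetoxy-4a,8-dimethyl-8a-nitro-1,2,3,4,4a,5,6,8a-octahydronaphthalen-2-yl]prop-2-enoate | C=C(C(=O)OC)[C@H]1C[C@@]2([N+](=O)[O-])C(C)=CCC[C@]2(C)C[C@H]1OC(C)=O | intermediate
16 | methyl 2-[3-acetoxy-4a,8-dimethyl-7-(nitrosooxy)-1,2,3,4,4a,5,6,7-octahydronaphthalen-2-yl]prop-2-enoate (3α-ONO; not isolated) | C=C(C(=O)OC)[C@H]1CC2=C(C)[C@H](ON=O)CC[C@]2(C)C[C@H]1OC(C)=O | intermediate
17 | methyl 2-[3-acetoxy-7-hydroxy-4a,8-dimethyl-1,2,3,4,4a,5,6,7-octahydronaphthalen-2-yl]prop-2-enoate (3α-OH) | C=C(C(=O)OC)[C@H]1CC2=C(C)[C@H](O)CC[C@]2(C)C[C@H]1OC(C)=O | intermediate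
18 | methyl 2-[3-acetoxy-4a,8-dimethyl-7-(2-methylpropanoyloxy)-1,2,3,4,4a,5,6,7-octahydronaphthalen-2-yl]prop-2-enoate (3β-ester) | C=C(C(=O)OC)[C@H]1CC2=C(C)[C@@H](OC(=O)C(C)C)CC[C@]2(C)C[C@H]1OC(C)=O | intermediate
19 | methyl 2-[3-acetoxy-8a-hydroperoxy-4a-methyl-8-methylidene-7-(2-methylpropanoyloxy)decahydronaphthalen-2-yl]prop-2-enoate (CNP0244758.1) | C=C(C(=O)OC)[C@H]1C[C@@]2(OO)C(=C)[C@@H](OC(=O)C(C)C)CC[C@]2(C)C[C@H]1OC(C)=O | target

Total step count: 15. Longest linear sequence: 15 steps (from geranyl acetate).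

**Steps most likely to fail**

Step 7. The two aldehydes may exchange roles in the aldol step, the aldol may lose water to the 7,8-enal, and facial control at C10 may be eroded by E/Z isomerisation of the iminium ion. The fallback sets out from 7 and returns at 10, forming the two bonds separately. MnO2 should oxidise only the allylic hydroxyl of 7 to give (2E,6E)-11-hydroxy-3,7-dimethyl-8-nitroundeca-2,6-dienal F1. With no second aldehyde present, the same prolinol ether catalyst should effect the nitro-Michael ring closure alone to give 2-[2-(3-hydroxypropyl)-1,3-dimethyl-2-nitrocyclohex-3-en-1-yl]acetaldehyde F2. Dess–Martin oxidation should then give dialdehyde 9, now isolated, and L-proline in DMSO should close ring B by a separate 6-enolexo aldol reaction to 10.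

Step 13. Homolysis of the C–N bond or loss of nitrous acid may give dienes instead of the sigmatropic shift, and radical recombination would scramble C3. The fallback sets out from 15 and returns at 17. Palladium(0)-catalysed allylic substitution with the nitro group as leaving group (Pd(PPh3)4, sodium chloroacetate, THF, 50 °C) should deliver the carboxylate to the less hindered allyl terminus C3 with net retention, giving methyl 2-[3-acetoxy-7-(chloroacetoxy)-4a,8-dimethyl-1,2,3,4,4a,5,6,7-octahydronaphthalen-2-yl]prop-2-enoate F3. Thiourea and NaHCO3 in ethanol should then remove the chloroacetyl group in the presence of the acetate to give 17.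

Step 14. The activated allylic alcohol may eliminate to a diene or ionise, so that inversion is incomplete. The fallback sets out from 17 and returns at 18, and it also makes the outcome independent of the C3 configuration delivered by step 13. MnO2 should oxidise the allylic alcohol to the enone methyl 2-[3-acetoxy-4a,8-dimethyl-7-oxo-1,2,3,4,4a,5,6,7-octahydronaphthalen-2-yl]prop-2-enoate F4. Luche reduction (NaBH4, CeCl3, MeOH, −78 °C) should add hydride axially from the α face, anti to the C10 methyl, to give the 3β-alcohol methyl 2-[3-acetoxy-7-hydroxy-4a,8-dimethyl-1,2,3,4,4a,5,6,7-octahydronaphthalen-2-yl]prop-2-enoate F5. Isobutyryl chloride, pyridine and DMAP should then give 18.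

**Further compounds**
F1 | step 7 | (2E,6E)-11-hydroxy-3,7-dimethyl-8-nitroundeca-2,6-dienal | OCCCC([N+](=O)[O-])/C(C)=C/CC/C(C)=C/C=O
F2 | step 7 | 2-[2-(3-hydroxypropyl)-1,3-dimethyl-2-nitrocyclohex-3-en-1-yl]acetaldehyde | OCCC[C@@]1([N+](=O)[O-])C(C)=CCC[C@]1(C)CC=O
F3 | step 13 | methyl 2-[3-acetoxy-7-(chloroacetoxy)-4a,8-dimethyl-1,2,3,4,4a,5,6,7-octahydronaphthalen-2-yl]prop-2-enoate (3α) | C=C(C(=O)OC)[C@H]1CC2=C(C)[C@H](OC(=O)CCl)CC[C@]2(C)C[C@H]1OC(C)=O
F4 | step 14 | methyl 2-[3-acetoxy-4a,8-dimethyl-7-oxo-1,2,3,4,4a,5,6,7-octahydronaphthalen-2-yl]prop-2-enoate | C=C(C(=O)OC)[C@H]1CC2=C(C)C(=O)CC[C@]2(C)C[C@H]1OC(C)=O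
F5 | step 14 | methyl 2-[3-acetoxy-7-hydroxy-4a,8-dimethyl-1,2,3,4,4a,5,6,7-octahydronaphthalen-2-yl]prop-2-enoate (3β-OH) | C=C(C(=O)OC)[C@H]1CC2=C(C)[C@@H](O)CC[C@]2(C)C[C@H]1OC(C)=O
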